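**Retrosynthetic overview** (locants C1–C7a are the indene locants of the target)
1. The C4 ester bond is cut last: hydrindenone alcohol (core acid masked as its 4-methoxybenzyl ester) plus (2E,4E,6R)-4,6-dimethylocta-2,4-dienoic acid, itself made from (R)-2-methylbutan-1-ol by two olefinations.
2. C4–OH comes from a vinylogous Rubottom oxidation of the enone; the 2-formylallyl chain at C1 from enolate alkylation followed by N-oxide oxidation.
3. Key step: a carbonylative ring expansion of a spiro[3.5] cyclobutanone (C1 shifts from C3a to C7a), which makes the cyclopentenone, the C7a quaternary centre and the C7 carboxyl in one operation.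
4. The spiro cyclobutanone comes from a keteniminium [2+2] on the diene obtained by methylenation of 2-methylcyclohex-2-en-1-one.
5. Ring order: six-membered ring (purchased), then the cyclobutanone, then the five-membered ring by expansion of the four-membered ring.

Assumption: (R)-2-methylbutan-1-ol is purchasable as the single enantiomer.

**Route**

Step 1
Reactants: 1 2-methylcyclohex-2-en-1-one
Product: 2 1-methyl-6-methylidenecyclohex-1-ene
Conditions: Ph3PCH3Br, KOtBu, THF, 0 to 25 °C
Reagents that add atoms: methyltriphenylphosphonium bromide, C[P+](c1ccccc1)(c1ccccc1)c1ccccc1.[Br-]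
Why: Wittig methylenation, in which the unstabilised ylide adds 1,2 to the enone carbonyl and the oxaphosphetane collapses to the exocyclic methylene; no stereocentre is formed.

Step 2
Reactants: 2 1-methyl-6-methylidenecyclohex-1-ene; 3 N,N-dimethylacetamide
Product: 6 5-methylspiro[3.5]non-5-en-2-one, via keteniminium triflate 4 (not isolated), via cyclobutaniminium triflate 5 (not isolated)
Conditions: 3, Tf2O, 2,4,6-collidine, ClCH2CH2Cl, -15 to 80 °C; then H2O, 25 °C
Reagents that add atoms: water, O
Why: Ghosez keteniminium [2+2] cycloaddition, in which the electrophilic central carbon of 4 bonds to the terminal CH2 of the s-trans-locked diene (best allyl cation, no [4+2] possible), ring closure at the adjacent ring carbon gives the 3,3-spiro iminium 5, and water hydrolyses it to the achiral cyclobutanone.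

Step 3
Reactants: 6 5-methylspiro[3.5]non-5-en-2-one
Product: 7 4-methoxybenzyl (7R,7aS)-7a-methyl-2-oxo-2,4,5,6,7,7a-hexahydro-1H-indene-7-carboxylate
Conditions: Pd(OCOCF3)2 (10 mol %), Bn-BOXAX (20 mol %; axis and oxazolines of like configuration, whichever enantiomer leads to the 7R,7aS series), p-benzoquinone (2 equiv), CO (1 atm), 4-MeOC6H4CH2OH (5 equiv), CH2Cl2, 25 °C
Reagents that add atoms: carbon monoxide, [C-]#[O+]; 4-methoxybenzyl alcohol, COc1ccc(CO)cc1
Why: Proposed new method: an enantioselective carbonylative Wagner–Meerwein ring expansion in which the cationic divalent palladium–bis(oxazoline) complex binds one enantiotopic face of the trisubstituted C=C, the strained cyclobutane C–C bond anti to palladium migrates to the methyl-bearing carbon (cyclobutylcarbinyl to cyclopentyl, roughly 20 kcal/mol of strain released), the tertiary cation left at the former spiro carbon loses the adjacent α-keto proton to give the enone, and the secondary alkylpalladium inserts CO with retention and is captured by the alcohol while benzoquinone reoxidises zerovalent palladium, so the ester ends trans to the migrated CH2 and cis to the new angular methyl and the ligand-controlled face choice sets (7R,7aS) (the sense of induction cannot be predicted, so the ligand enantiomer is not assigned in advance); the closest known reaction types are the enantioselective palladium-catalysed Wacker-cyclisation/alkoxycarbonylation domino reaction, palladium- and platinum-catalysed ring expansions of alkylidenecyclopropanes and vinylcyclobutanols, and acid-mediated cyclobutylcarbinyl ring expansions.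

Step 4
Reactants: 7 4-methoxybenzyl (7R,7aS)-7a-methyl-2-oxo-2,4,5,6,7,7a-hexahydro-1H-indene-7-carboxylate; 8 3-bromo-2-(bromomethyl)prop-1-ene
Product: 9 4-methoxybenzyl (1R,7R,7aS)-1-[2-(bromomethyl)prop-2-en-1-yl]-7a-methyl-2-oxo-2,4,5,6,7,7a-hexahydro-1H-indene-7-carboxylate
Conditions: LiN(iPr)2, THF, -78 °C; then added to 8 (3 equiv), DMPU, -78 to -40 °C
Reagents that add atoms: none
Why: Kinetic α'-deprotonation of the cyclopentenone gives the cross-conjugated C1 enolate, which is alkylated (SN2 enolate alkylation) on the face anti to the C7 ring branch, i.e. cis to the angular methyl (1R); this face preference is argued from sterics rather than certain, but C1 is epimerisable and 1R is expected to be the thermodynamic epimer as well.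

Step 5
Reactants: 9 4-methoxybenzyl (1R,7R,7aS)-1-[2-(bromomethyl)prop-2-en-1-yl]-7a-methyl-2-oxo-2,4,5,6,7,7a-hexahydro-1H-indene-7-carboxylate
Product: 10 4-methoxybenzyl (1R,7R,7aS)-1-(2-formylprop-2-en-1-yl)-7a-methyl-2-oxo-2,4,5,6,7,7a-hexahydro-1H-indene-7-carboxylate
Conditions: N-methylmorpholine N-oxide (3 equiv), NaHCO3, MeCN, 0 to 25 °C
Reagents that add atoms: N-methylmorpholine N-oxide, C[N+]1([O-])CCOCC1
Why: N-oxide oxidation of an allylic bromide (Kornblum-type), in which SN2 displacement by the N-oxide oxygen and base-induced N–O cleavage give the α-methylene aldehyde under near-neutral conditions that leave the enone, the ester and the stereocentres untouched.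

Step 6
Reactants: 10 4-methoxybenzyl (1R,7R,7aS)-1-(2-formylprop-2-en-1-yl)-7a-methyl-2-oxo-2,4,5,6,7,7a-hexahydro-1H-indene-7-carboxylate
Product: 12 4-methoxybenzyl (1R,4S,7R,7aS)-1-(2-formylprop-2-en-1-yl)-4-hydroxy-7a-methyl-2-oxo-2,4,5,6,7,7a-hexahydro-1H-indene-7-carboxylate, via silyl dienol ether 11 (not isolated)
Conditions: TMSOTf, Et3N, CH2Cl2, -78 to 0 °C; then dimethyldioxirane, acetone, -78 °C; then 1 M HCl, THF, 0 °C
Reagents that add atoms: dimethyldioxirane, CC1(C)OO1
Why: Vinylogous Rubottom oxidation, in which soft enolisation gives the extended 2-silyloxy diene 11 (γ-deprotonation at C4, C1 being tertiary and hindered), its electron-rich C3a=C4 bond is oxidised far faster than the enal alkene, and axial attack through a chair-like transition state (as in the 6β-hydroxylation of steroidal 3,5-dienol ethers) places the new OH cis to the angular methyl (4S).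

Step 7
Reactants: 13 (R)-2-methylbutan-1-ol
Product: 15 (2E,4R)-2,4-dimethylhex-2-enal, via (R)-2-methylbutanal 14 (not isolated)
Conditions: TEMPO (10 mol %), PhI(OAc)2, CH2Cl2, 25 °C; then Ph3P=C(CH3)CHO, toluene, 80 °C
Reagents that add atoms: 2-(triphenylphosphoranylidene)propanal, CC(C=O)=P(c1ccccc1)(c1ccccc1)c1ccccc1
Why: TEMPO/PhI(OAc)2 oxidation gives the configurationally labile aldehyde 14 without base and it is trapped in the same flask by Wittig olefination with the formyl-stabilised ylide, which gives the (E)-trisubstituted enal; the stereocentre comes from 13 and is not touched.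

Step 8
Reactants: 15 (2E,4R)-2,4-dimethylhex-2-enal
Product: 16 (2E,4E,6R)-4,6-dimethylocta-2,4-dienoic acid
Conditions: (EtO)2P(O)CH2CO2H, n-BuLi (2 equiv), THF, -78 to 25 °C; then 1 M HCl
Reagents that add atoms: diethylphosphonoacetic acid, CCOP(=O)(CC(=O)O)OCC
Why: Horner–Wadsworth–Emmons olefination with the dianion of the phosphonoacetic acid gives the (2E)-acid directly, and the amine-free low-temperature conditions avoid dienamine formation, so the γ-stereocentre is not epimerised.

Step 9
Reactants: 12 4-methoxybenzyl (1R,4S,7R,7aS)-1-(2-formylprop-2-en-1-yl)-4-hydroxy-7a-methyl-2-oxo-2,4,5,6,7,7a-hexahydro-1H-indene-7-carboxylate; 16 (2E,4E,6R)-4,6-dimethylocta-2,4-dienoic acid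
Product: 17 4-methoxybenzyl (1R,4S,7R,7aS)-4-{[(2E,4E,6R)-4,6-dimethylocta-2,4-dienoyl]oxy}-1-(2-formylprop-2-en-1-yl)-7a-methyl-2-oxo-2,4,5,6,7,7a-hexahydro-1H-indene-7-carboxylate
Conditions: DCC, DMAP (20 mol %), CH2Cl2, 0 to 25 °C
Reagents that add atoms: none
Why: Steglich esterification (carbodiimide activation, DMAP acyl transfer) acylates the only hydroxyl group with retention at C4.

Step 10
Reactants: 17 4-methoxybenzyl (1R,4S,7R,7aS)-4-{[(2E,4E,6R)-4,6-dimethylocta-2,4-dienoyl]oxy}-1-(2-formylprop-2-en-1-yl)-7a-methyl-2-oxo-2,4,5,6,7,7a-hexahydro-1H-indene-7-carboxylate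
Product: 18 (1R,4S,7R,7aS)-4-{[(2E,4E,6R)-4,6-dimethylocta-2,4-dienoyl]oxy}-1-(2-formylprop-2-en-1-yl)-7a-methyl-2-oxo-2,4,5,6,7,7a-hexahydro-1H-indene-7-carboxylic acid
Conditions: CF3CO2H, anisole, CH2Cl2, 0 °C
Reagents that add atoms: none
Why: Acidolysis of the 4-methoxybenzyl ester (SN1 cleavage through the 4-methoxybenzyl cation, trapped by anisole) frees the acid, while the secondary allylic dienoate (its cation would be destabilised by the enone), the enal and the enone are stable to CF3CO2H at 0 °C.

**Compound list**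
1 | 2-methylcyclohex-2-en-1-one | CC1=CCCCC1=O | starting material
2 | 1-methyl-6-methylidenecyclohex-1-ene | CC1=CCCCC1=C | intermediate
3 | N,N-dimethylacetamide | CC(=O)N(C)C | starting material
4 | N-ethenylidene-N-methylmethanaminium trifluoromethanesulfonate (keteniminium triflate) | C=C=[N+](C)C.[O-]S(=O)(=O)C(F)(F)F | intermediate
5 | N,N-dimethyl-5-methylspiro[3.5]non-5-en-2-iminium trifluoromethanesulfonate (cyclobutaniminium triflate) | CC1=CCCCC12CC(=[N+](C)C)C2.[O-]S(=O)(=O)C(F)(F)F | intermediate
6 | 5-methylspiro[3.5]non-5-en-2-one | CC1=CCCCC12CC(=O)C2 | intermediate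
7 | 4-methoxybenzyl (7R,7aS)-7a-methyl-2-oxo-2,4,5,6,7,7a-hexahydro-1H-indene-7-carboxylate | C1C(=O)C=C2CCC[C@@H](C(=O)OCc3ccc(OC)cc3)[C@@]21C | intermediate
8 | 3-bromo-2-(bromomethyl)prop-1-ene | C=C(CBr)CBr | starting material
9 | 4-methoxybenzyl (1R,7R,7aS)-1-[2-(bromomethyl)prop-2-en-1-yl]-7a-methyl-2-oxo-2,4,5,6,7,7a-hexahydro-1H-indene-7-carboxylate | C=C(CBr)C[C@H]1C(=O)C=C2CCC[C@@H](C(=O)OCc3ccc(OC)cc3)[C@@]21C | intermediate
10 | 4-methoxybenzyl (1R,7R,7aS)-1-(2-formylprop-2-en-1-yl)-7a-methyl-2-oxo-2,4,5,6,7,7a-hexahydro-1H-indene-7-carboxylate | C=C(C=O)C[C@H]1C(=O)C=C2CCC[C@@H](C(=O)OCc3ccc(OC)cc3)[C@@]21C | intermediate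
11 | 4-methoxybenzyl (1R,7R,7aS)-1-(2-formylprop-2-en-1-yl)-7a-methyl-2-(trimethylsilyloxy)-5,6,7,7a-tetrahydro-1H-indene-7-carboxylate (silyl dienol ether) | C=C(C=O)C[C@H]1C(O[Si](C)(C)C)=CC2=CCC[C@@H](C(=O)OCc3ccc(OC)cc3)[C@@]21C | intermediate
12 | 4-methoxybenzyl (1R,4S,7R,7aS)-1-(2-formylprop-2-en-1-yl)-4-hydroxy-7a-methyl-2-oxo-2,4,5,6,7,7a-hexahydro-1H-indene-7-carboxylate | C=C(C=O)C[C@H]1C(=O)C=C2[C@@H](O)CC[C@@H](C(=O)OCc3ccc(OC)cc3)[C@@]21C | intermediate
13 | (R)-2-methylbutan-1-ol | OC[C@H](C)CC | starting material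
14 | (R)-2-methylbutanal | O=C[C@H](C)CC | intermediate
15 | (2E,4R)-2,4-dimethylhex-2-enal | O=C/C(C)=C/[C@H](C)CC | intermediate
16 | (2E,4E,6R)-4,6-dimethylocta-2,4-dienoic acid | OC(=O)/C=C/C(C)=C/[C@H](C)CC | intermediate
17 | 4-methoxybenzyl (1R,4S,7R,7aS)-4-{[(2E,4E,6R)-4,6-dimethylocta-2,4-dienoyl]oxy}-1-(2-formylprop-2-en-1-yl)-7a-methyl-2-oxo-2,4,5,6,7,7a-hexahydro-1H-indene-7-carboxylate | C=C(C=O)C[C@H]1C(=O)C=C2[C@@H](OC(=O)/C=C/C(C)=C/[C@H](C)CC)CC[C@@H](C(=O)OCc3ccc(OC)cc3)[C@@]21C | intermediate
18 | (1R,4S,7R,7aS)-4-{[(2E,4E,6R)-4,6-dimethylocta-2,4-dienoyl]oxy}-1-(2-formylprop-2-en-1-yl)-7a-methyl-2-oxo-2,4,5,6,7,7a-hexahydro-1H-indene-7-carboxylic acid (CNP0302671.3) | C=C(C=O)C[C@H]1C(=O)C=C2[C@@H](OC(=O)/C=C/C(C)=C/[C@H](C)CC)CC[C@@H](C(=O)O)[C@@]21C | target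

**Step count and risks**

Total: 10 steps. Longest linear sequence: 8 steps (steps 1 to 6, then 9 and 10); the acid 16 is made in 2 steps in parallel.

The three steps most likely to fail:

The carbonylative ring expansion of step 3 is unprecedented; β-hydride elimination from the secondary alkylpalladium, allylic C–H palladation or poor enantiocontrol could defeat it. The fallback uses known chemistry, sets out from 1 and comes back at 7. Copper-catalysed conjugate addition of CH2=CHMgBr (CuI cat.) to 1 and alkylation of the enolate with 3-bromo-2-methoxyprop-1-ene, trans to the new vinyl group, give racemic rac-(2S,3S)-3-ethenyl-2-(2-methoxyprop-2-en-1-yl)-2-methylcyclohexan-1-one F1. Dilute HCl hydrolyses the enol ether to rac-(2S,3S)-3-ethenyl-2-methyl-2-(2-oxopropyl)cyclohexan-1-one F2. OsO4 (cat.) with KHSO5 cleaves the vinyl group to rac-(1R,2S)-2-methyl-3-oxo-2-(2-oxopropyl)cyclohexane-1-carboxylic acid F3. KOH in MeOH closes the cyclopentenone by intramolecular aldol condensation, and the racemic acid is resolved by crystallisation of its 1-phenylethylammonium salt (amine enantiomer chosen by screening) to (7R,7aS)-7a-methyl-2-oxo-2,4,5,6,7,7a-hexahydro-1H-indene-7-carboxylic acid F4. 4-Methoxybenzyl chloride and Cs2CO3 in DMF then give 7.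

In step 6 the dienol ether may form on the wrong side, oxidation may occur at C3 instead of C4, or the C4 epimer may form. The fallback sets out from 10 and comes back at 12: direct allylic C–H hydroxylation at C4 with SeO2 (cat.) and tBuOOH in CH2Cl2, an ene reaction followed by a [2,3]-shift that needs no enol ether and has only one allylic C–H position available on that alkene; it makes no new compound (F0).

In step 4 the bifunctional dibromide can alkylate twice or cyclise onto the enolate oxygen. The fallback sets out from 7 and comes back at 10, bypassing 9. The same lithium enolate is alkylated with 2,3-dibromoprop-1-ene, a monofunctional allylic bromide, to give 4-methoxybenzyl (1R,7R,7aS)-1-(2-bromoprop-2-en-1-yl)-7a-methyl-2-oxo-2,4,5,6,7,7a-hexahydro-1H-indene-7-carboxylate F5. Reductive carbonylation of the alkenyl bromide with Pd(PPh3)4, CO and Bu3SnH then gives the α-methylene aldehyde 10.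

**Further compounds**
F1 | step 3 | rac-(2S,3S)-3-ethenyl-2-(2-methoxyprop-2-en-1-yl)-2-methylcyclohexan-1-one | O=C1CCC[C@@H](C=C)[C@@]1(CC(OC)=C)C
F2 | step 3 | rac-(2S,3S)-3-ethenyl-2-methyl-2-(2-oxopropyl)cyclohexan-1-one | O=C1CCC[C@@H](C=C)[C@@]1(CC(C)=O)C
F3 | step 3 | rac-(1R,2S)-2-methyl-3-oxo-2-(2-oxopropyl)cyclohexane-1-carboxylic acid | O=C1CCC[C@@H](C(=O)O)[C@@]1(CC(C)=O)C
F4 | step 3 | (7R,7aS)-7a-methyl-2-oxo-2,4,5,6,7,7a-hexahydro-1H-indene-7-carboxylic acid | C1C(=O)C=C2CCC[C@@H](C(=O)O)[C@@]21C
F5 | step 4 | 4-methoxybenzyl (1R,7R,7aS)-1-(2-bromoprop-2-en-1-yl)-7a-methyl-2-oxo-2,4,5,6,7,7a-hexahydro-1H-indene-7-carboxylate | C=C(Br)C[C@H]1C(=O)C=C2CCC[C@@H](C(=O)OCc3ccc(OC)cc3)[C@@]21C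
F0 | step 6 | none | none
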